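**Plan**
- Retrosynthesis: the acetate goes back to olivil, then to the C9 carboxylic acid, then to a cis-fused furo[3,4-c]furanone whose lactone ties the benzyl carbon C7′ to C9. Last, C5–C4 and C2–C3 are cut together as a [3+2] cycloaddition.
- Enabling feature: the ether unit C2–O1–C5 (aryl on C2, unsubstituted C5 methylene) is the imprint of a vanillin-derived carbonyl ylide. The C3–C4 bond (oxygen on C4, the C9 carbon on C3 cis to the C4 benzyl carbon) is the enol-ether C=C bond of a 5-aryl tetronate (4-alkoxybutenolide).
- Forward: racemic mandelate → keto ester → (R)-mandelate → 4-benzyloxy-5-arylbutenolide; O-benzylvanillin → bis(silylmethyl) acetal; the ylide cycloaddition builds the oxolane on the butenolide. One hydrogenolysis removes three benzyl groups and opens the lactone at its benzylic C–O bond; borane reduction and lipase acetylation finish.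
- Stereochemistry: one stereocenter (the butenolide γ-carbon C7′, set by asymmetric transfer hydrogenation) relays C3 and C4 (anti face) and C2 (exo approach) in the single cycloaddition, and is then erased as the benzyl CH2.

Key step: step 6

Remark: the four starting materials are taken as purchasable; atom labels are oxolane O1, C2 (aryl), C3, C4, C5, with C9 the CH2OAc carbon and C7′ the benzyl carbon on C4 (the γ-carbon of butenolide 7).

**Step 1**
Reactants: 1 rac-4-hydroxy-3-methoxymandelic acid
Product: 2 benzyl rac-2-[4-(benzyloxy)-3-methoxyphenyl]-2-hydroxyacetate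
Conditions: BnBr (2.3 equiv), K2CO3 (3 equiv), DMF, rt
Reagents that add atoms: benzyl bromide BrCc1ccccc1
Why: Williamson-type O-alkylation, in which carbonate deprotonates only the carboxylic acid and the phenol, so the benzyl ester and aryl benzyl ether should form while the secondary alcohol stays free and the center stays racemic.

**Step 2**
Reactants: 2 benzyl rac-2-[4-(benzyloxy)-3-methoxyphenyl]-2-hydroxyacetate
Product: 3 benzyl 2-[4-(benzyloxy)-3-methoxyphenyl]-2-oxoacetate
Conditions: Dess–Martin periodinane (1.3 equiv), CH2Cl2, rt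
Reagents that add atoms: none
Why: Dess–Martin oxidation of the benzylic α-hydroxy ester to the α-keto ester under neutral conditions that the benzyl ester and ether tolerate; the racemic center is removed so that it can be reset by catalysis.

**Step 3**
Reactants: 3 benzyl 2-[4-(benzyloxy)-3-methoxyphenyl]-2-oxoacetate
Product: 4 benzyl (2R)-2-[4-(benzyloxy)-3-methoxyphenyl]-2-hydroxyacetate
Conditions: RuCl[(S,S)-TsDPEN](p-cymene) (1 mol %), HCO2H–Et3N (5:2), DMF, rt
Reagents that add atoms: none
Why: Noyori asymmetric transfer hydrogenation of an aryl ketone, in which the substrate should dock through the arene CH/π contact as acetophenone does, so that the (S,S)-catalyst delivers hydride to the face giving the (R)-carbinol (the descriptor differs from the acetophenone case only because CO2Bn outranks aryl); the benzyl groups are inert.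

**Step 4**
Reactants: 4 benzyl (2R)-2-[4-(benzyloxy)-3-methoxyphenyl]-2-hydroxyacetate; 5 (triphenylphosphoranylidene)ketene
Product: 7 (5R)-4-(benzyloxy)-5-[4-(benzyloxy)-3-methoxyphenyl]furan-2(5H)-one, via phosphorane ester 6 (not isolated)
Conditions: 5 (1.2 equiv), PhCO2H (5 mol %), THF, 60 °C
Reagents that add atoms: none
Why: Domino addition/intramolecular Wittig olefination, in which the alcohol adds across the C=C=O unit to give ester-stabilized ylide 6, which olefinates the neighbouring benzyl ester carbonyl in a five-membered ring closure, so that the ester benzyloxy group becomes the enol-ether substituent and the stereocenter, not a reacting atom, should be retained.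

**Step 5**
Reactants: 8 4-(benzyloxy)-3-methoxybenzaldehyde; 9 (trimethylsilyl)methanol
Product: 10 1-(benzyloxy)-4-{bis[(trimethylsilyl)methoxy]methyl}-2-methoxybenzene
Conditions: 9 (2.5 equiv), p-TsOH·H2O (1 mol %), benzene, reflux, Dean–Stark trap
Reagents that add atoms: none
Why: Acid-catalysed acetalization of an aromatic aldehyde with a primary alcohol, driven by azeotropic removal of water; no stereocenter is formed.

**Step 6**
Reactants: 10 1-(benzyloxy)-4-{bis[(trimethylsilyl)methoxy]methyl}-2-methoxybenzene (2.5 equiv); 7 (5R)-4-(benzyloxy)-5-[4-(benzyloxy)-3-methoxyphenyl]furan-2(5H)-one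
Product: 13 (3R,3aS,6S,6aR)-3a-(benzyloxy)-3,6-bis[4-(benzyloxy)-3-methoxyphenyl]tetrahydro-1H-furo[3,4-c]furan-1-one, via α-chloro ether 11 (not isolated), via carbonyl ylide 12 (not isolated)
Conditions: (a) 10, AcCl (1 equiv per 10), CH2Cl2, 0 °C to rt, then evaporation; (b) slow addition of crude 11 to 7 and CsF (4 equiv), MeCN, 0 °C to rt
Reagents that add atoms: none
Why: Proposed new method: AcCl turns acetal 10 into α-chloro ether 11, fluoride attack at silicon then expels chloride (1,3-elimination) to give the nonstabilized carbonyl ylide 12, and this 4π dipole should add suprafacially across the C3=C4 enol-ether double bond of butenolide 7 in a concerted, asynchronous 1,3-dipolar cycloaddition in which the carbanion-like CH2 terminus bonds to the electrophilic β-carbon (C4) and the aryl-stabilized oxocarbenium terminus to the α-carbon (C3). The closest known reaction type is the [3+2] cycloaddition of silicon-derived nonstabilized carbonyl ylides with acrylates, fumarates, enones and alkynoates; what is new is the dipolarophile, a β-alkoxy-β-substituted butenolide whose acceptor strength is lowered by the alkoxy group, which is why the cheap ylide precursor is used in excess and added slowly. The oxolane ring is closed by cycloaddition (both C–C bonds formed in one [4π+2π] event, not by a separate ionic ring closure), so the new ring is necessarily cis-fused to the lactone, which places the future benzyl carbon C7′ and C9 cis on the oxolane. The stereocenters at C3 and C4 are set by approach of the dipole to the face of the flat butenolide opposite the aryl group on the γ-carbon, the only stereocenter of 7, which sits directly beside the reacting β-carbon; the stereocenter at C2 is set by an exo transition state of the E-configured ylide, which places its aryl group on the convex face, trans to the lactone carbonyl. The step needs regioselectivity, secured by the matched polarization of dipole and push–pull alkene, facial selectivity, secured by the γ-aryl group, and configurational survival of 7 before it reacts, for which fluoride is kept as sparingly soluble CsF at low temperature.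

**Step 7**
Reactants: 13 (3R,3aS,6S,6aR)-3a-(benzyloxy)-3,6-bis[4-(benzyloxy)-3-methoxyphenyl]tetrahydro-1H-furo[3,4-c]furan-1-one
Product: 14 (2S,3R,4S)-4-hydroxy-4-(4-hydroxy-3-methoxybenzyl)-2-(4-hydroxy-3-methoxyphenyl)tetrahydrofuran-3-carboxylic acid
Conditions: H2 (1 atm), Pd(OH)2/C, EtOAc–MeOH, rt, stopped when the lactone is consumed
Reagents that add atoms: none
Why: Catalytic hydrogenolysis of benzylic C–O bonds, in which the two aryl benzyl ethers, the tertiary benzyl ether and the benzylic acyloxy C–O bond of the γ-aryl lactone (carboxylate as leaving group) should cleave while the benzylic ring-ether bond C2–O1 (alkoxide as leaving group) is slower and should survive; C2, C3 and C4 are untouched and the relay stereocenter becomes CH2.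

**Step 8**
Reactants: 14 (2S,3R,4S)-4-hydroxy-4-(4-hydroxy-3-methoxybenzyl)-2-(4-hydroxy-3-methoxyphenyl)tetrahydrofuran-3-carboxylic acid
Product: 15 (3S,4R,5S)-3-(4-hydroxy-3-methoxybenzyl)-5-(4-hydroxy-3-methoxyphenyl)-4-(hydroxymethyl)tetrahydrofuran-3-ol (olivil)
Conditions: BH3·THF (6 equiv), THF, 0 °C to rt; MeOH quench and evaporation
Reagents that add atoms: none
Why: Borane reduction of a carboxylic acid through the acyloxyborane, chemoselective beside phenols and the tertiary alcohol, which only consume hydride as borates that methanol cleaves; no stereocenter is affected.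

**Step 9**
Reactants: 15 (3S,4R,5S)-3-(4-hydroxy-3-methoxybenzyl)-5-(4-hydroxy-3-methoxyphenyl)-4-(hydroxymethyl)tetrahydrofuran-3-ol (olivil)
Product: 16 [(2S,3R,4S)-4-hydroxy-4-(4-hydroxy-3-methoxybenzyl)-2-(4-hydroxy-3-methoxyphenyl)tetrahydrofuran-3-yl]methyl acetate (olivil monoacetate)
Conditions: Novozym 435 (immobilized Candida antarctica lipase B), vinyl acetate (5 equiv), THF, 40 °C
Reagents that add atoms: vinyl acetate C=COC(C)=O
Why: Lipase-catalysed transesterification with an irreversible acyl donor, which should acylate only the primary aliphatic hydroxyl because phenols and the tertiary alcohol are not accepted by the acyl-enzyme; no stereocenter is affected.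

**Compound list**
1 | rac-4-hydroxy-3-methoxymandelic acid | COc1cc(C(O)C(=O)O)ccc1O | starting material
2 | benzyl rac-2-[4-(benzyloxy)-3-methoxyphenyl]-2-hydroxyacetate | COc1cc(C(O)C(=O)OCc2ccccc2)ccc1OCc1ccccc1 | intermediate
3 | benzyl 2-[4-(benzyloxy)-3-methoxyphenyl]-2-oxoacetate | COc1cc(C(=O)C(=O)OCc2ccccc2)ccc1OCc1ccccc1 | intermediate
4 | benzyl (2R)-2-[4-(benzyloxy)-3-methoxyphenyl]-2-hydroxyacetate | COc1cc([C@@H](O)C(=O)OCc2ccccc2)ccc1OCc1ccccc1 | intermediate
5 | (triphenylphosphoranylidene)ketene | O=C=C=P(c1ccccc1)(c1ccccc1)c1ccccc1 | starting material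
6 | benzyl (2R)-2-[4-(benzyloxy)-3-methoxyphenyl]-2-{[(triphenylphosphoranylidene)acetyl]oxy}acetate (phosphorane ester, not isolated) | O=C(C=P(c1ccccc1)(c1ccccc1)c1ccccc1)O[C@H](c1ccc(OCc2ccccc2)c(OC)c1)C(=O)OCc1ccccc1 | intermediate
7 | (5R)-4-(benzyloxy)-5-[4-(benzyloxy)-3-methoxyphenyl]furan-2(5H)-one | O=C1O[C@H](c2ccc(OCc3ccccc3)c(OC)c2)C(OCc2ccccc2)=C1 | intermediate
8 | 4-(benzyloxy)-3-methoxybenzaldehyde | COc1cc(C=O)ccc1OCc1ccccc1 | starting material
9 | (trimethylsilyl)methanol | C[Si](C)(C)CO | starting material
10 | 1-(benzyloxy)-4-{bis[(trimethylsilyl)methoxy]methyl}-2-methoxybenzene | COc1cc(C(OC[Si](C)(C)C)OC[Si](C)(C)C)ccc1OCc1ccccc1 | intermediate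
11 | 1-(benzyloxy)-4-{chloro[(trimethylsilyl)methoxy]methyl}-2-methoxybenzene (racemic α-chloro ether, not isolated) | COc1cc(C(Cl)OC[Si](C)(C)C)ccc1OCc1ccccc1 | intermediate
12 | (E)-carbonyl ylide of 4-(benzyloxy)-3-methoxybenzaldehyde with a CH2 terminus (not isolated) | [CH2-]/[O+]=C/c1ccc(OCc2ccccc2)c(OC)c1 | intermediate
13 | (3R,3aS,6S,6aR)-3a-(benzyloxy)-3,6-bis[4-(benzyloxy)-3-methoxyphenyl]tetrahydro-1H-furo[3,4-c]furan-1-one | O=C1O[C@H](c2ccc(OCc3ccccc3)c(OC)c2)[C@@]2(OCc3ccccc3)CO[C@H](c3ccc(OCc4ccccc4)c(OC)c3)[C@@H]12 | intermediate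
14 | (2S,3R,4S)-4-hydroxy-4-(4-hydroxy-3-methoxybenzyl)-2-(4-hydroxy-3-methoxyphenyl)tetrahydrofuran-3-carboxylic acid | COc1cc(C[C@@]2(O)CO[C@H](c3ccc(O)c(OC)c3)[C@H]2C(=O)O)ccc1O | intermediate
15 | (3S,4R,5S)-3-(4-hydroxy-3-methoxybenzyl)-5-(4-hydroxy-3-methoxyphenyl)-4-(hydroxymethyl)tetrahydrofuran-3-ol (olivil) | COc1cc(C[C@@]2(O)CO[C@H](c3ccc(O)c(OC)c3)[C@H]2CO)ccc1O | intermediate
16 | [(2S,3R,4S)-4-hydroxy-4-(4-hydroxy-3-methoxybenzyl)-2-(4-hydroxy-3-methoxyphenyl)tetrahydrofuran-3-yl]methyl acetate (olivil monoacetate) | COc1cc(C[C@@]2(O)CO[C@H](c3ccc(O)c(OC)c3)[C@H]2COC(C)=O)ccc1O | target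

**Step count**
Total steps: 9. Longest linear sequence: 8 (steps 1–4 and 6–9); step 5 is the second branch.

**Steps most likely to fail**

1. Step 6 (the step that carries the label). The dipole may be consumed by dimerization or protonation faster than it adds to the deactivated, trisubstituted push–pull alkene. The benzylic γ-proton of 7 may be removed by fluoride or by the ylide, which would erode enantiomeric purity, and exo/endo control at C2 may be poor. Alkoxide may also be lost from C4 of the adduct by β-elimination.
 Fallback (known chemistry, sets out from 8, returns at 16): aldehyde 8 would be vinylated by catalytic asymmetric addition of divinylzinc with a chiral β-amino alcohol ligand to give (S)-1-[4-(benzyloxy)-3-methoxyphenyl]prop-2-en-1-ol F1. O-Propargylation (NaH, propargyl bromide) would give 1-(benzyloxy)-2-methoxy-4-[(1S)-1-(prop-2-yn-1-yloxy)prop-2-en-1-yl]benzene F2. Sonogashira coupling with 1-(benzyloxy)-4-iodo-2-methoxybenzene (PdCl2(PPh3)2, CuI, Et3N) would give the diaryl enyne ether F3, and mCPBA epoxidation of the vinyl group the oxirane F4 (configuration at the new oxirane carbon is immaterial). Opening of F4 with Cp2TiCl (trivalent titanium, from Cp2TiCl2 and Zn, Nugent–RajanBabu conditions) would give the C3 radical, which closes 5-exo-dig onto the alkyne to give the 2,3-trans 4-arylidene oxolane alcohol F5. Acetylation (Ac2O, pyridine) would give acetate F6, and epoxidation of the exocyclic alkene anti to the C3 substituent (mCPBA, NaHCO3) the spiro-epoxide F7. Hydrogenolysis (H2, Pd/C) of the benzylic epoxide C–O bond and of the two aryl benzyl ethers would then deliver 16.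

2. Step 7. Hydrogenolysis may not stop cleanly: cleavage of the hindered tertiary benzyl ether or of the lactone may lag while the benzylic C2–O1 bond of the oxolane starts to cleave (over-reduction with ring opening).
 Fallback (sets out from 13, returns at 16): the benzylic lactone oxygen would be removed by radical instead of catalytic means. LiAlH4 would reduce 13 to the diol F8. The primary hydroxyl would be acetylated selectively (AcCl, 2,4,6-collidine, −78 °C) to the monoacetate F9. The remaining benzylic secondary alcohol would be converted to the phenyl thionocarbonate F10 (PhOC(S)Cl, DMAP, pyridine) and removed by Barton–McCombie deoxygenation (Bu3SnH, AIBN, toluene, 80 °C) to give the tribenzyl ether F11. A brief hydrogenolysis of the three benzyl ethers (H2, Pd/C) would then give 16 without having to break a benzylic C–O bond of the skeleton.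

3. Step 4. Configuration may be lost by enolization of the doubly activated γ-C–H (benzylic and vinylogous to the lactone carbonyl) under the warm, mildly basic conditions of the domino Wittig reaction.
 Fallback (sets out from 2, returns at 7): asymmetric catalysis would be replaced by resolution. Racemic hydroxy ester 2 would be treated directly with 5 to give, via the racemic phosphorane ester F12, the racemic tetronate F13. Preparative chromatography of F13 on a chiral stationary phase would provide 7; steps 2 and 3 are then not needed.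

**Further compounds**
F1 | step 6 | (S)-1-[4-(benzyloxy)-3-methoxyphenyl]prop-2-en-1-ol | C=C[C@H](O)c1ccc(OCc2ccccc2)c(OC)c1
F2 | step 6 | 1-(benzyloxy)-2-methoxy-4-[(1S)-1-(prop-2-yn-1-yloxy)prop-2-en-1-yl]benzene | C=C[C@H](OCC#C)c1ccc(OCc2ccccc2)c(OC)c1
F3 | step 6 | 1-(benzyloxy)-4-[(1S)-1-({3-[4-(benzyloxy)-3-methoxyphenyl]prop-2-yn-1-yl}oxy)prop-2-en-1-yl]-2-methoxybenzene | C=C[C@H](OCC#Cc1ccc(OCc2ccccc2)c(OC)c1)c1ccc(OCc2ccccc2)c(OC)c1
F4 | step 6 | 2-[(R)-[4-(benzyloxy)-3-methoxyphenyl]({3-[4-(benzyloxy)-3-methoxyphenyl]prop-2-yn-1-yl}oxy)methyl]oxirane (both oxirane epimers) | C1OC1[C@H](OCC#Cc1ccc(OCc2ccccc2)c(OC)c1)c1ccc(OCc2ccccc2)c(OC)c1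
F5 | step 6 | [(2S,3R)-2-[4-(benzyloxy)-3-methoxyphenyl]-4-[4-(benzyloxy)-3-methoxybenzylidene]tetrahydrofuran-3-yl]methanol (alkene isomers) | COc1cc(C=C2CO[C@H](c3ccc(OCc4ccccc4)c(OC)c3)[C@H]2CO)ccc1OCc1ccccc1
F6 | step 6 | [(2S,3R)-2-[4-(benzyloxy)-3-methoxyphenyl]-4-[4-(benzyloxy)-3-methoxybenzylidene]tetrahydrofuran-3-yl]methyl acetate | COc1cc(C=C2CO[C@H](c3ccc(OCc4ccccc4)c(OC)c3)[C@H]2COC(C)=O)ccc1OCc1ccccc1
F7 | step 6 | spiro-epoxide of F6 at the exocyclic alkene, oxirane oxygen on C4 trans to the C3 acetoxymethyl group | COc1cc(C2O[C@@]23CO[C@H](c2ccc(OCc4ccccc4)c(OC)c2)[C@H]3COC(C)=O)ccc1OCc1ccccc1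
F8 | step 7 | diol from lactone opening of 13: (R)-configured benzylic alcohol at C7′ and CH2OH at C9, other centers as in 13 | O[C@H](c1ccc(OCc2ccccc2)c(OC)c1)[C@@]1(OCc2ccccc2)CO[C@H](c2ccc(OCc3ccccc3)c(OC)c2)[C@H]1CO
F9 | step 7 | primary monoacetate of F8 | O[C@H](c1ccc(OCc2ccccc2)c(OC)c1)[C@@]1(OCc2ccccc2)CO[C@H](c2ccc(OCc3ccccc3)c(OC)c2)[C@H]1COC(C)=O
F10 | step 7 | O-phenyl thionocarbonate of F9 at the benzylic alcohol | S=C(Oc1ccccc1)O[C@H](c1ccc(OCc2ccccc2)c(OC)c1)[C@@]1(OCc2ccccc2)CO[C@H](c2ccc(OCc3ccccc3)c(OC)c2)[C@H]1COC(C)=O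
F11 | step 7 | [(2S,3R,4S)-4-(benzyloxy)-4-[4-(benzyloxy)-3-methoxybenzyl]-2-[4-(benzyloxy)-3-methoxyphenyl]tetrahydrofuran-3-yl]methyl acetate | COc1cc(C[C@@]2(OCc3ccccc3)CO[C@H](c3ccc(OCc4ccccc4)c(OC)c3)[C@H]2COC(C)=O)ccc1OCc1ccccc1
F12 | step 4 | racemic benzyl 2-[4-(benzyloxy)-3-methoxyphenyl]-2-{[(triphenylphosphoranylidene)acetyl]oxy}acetate (not isolated) | O=C(C=P(c1ccccc1)(c1ccccc1)c1ccccc1)OC(c1ccc(OCc2ccccc2)c(OC)c1)C(=O)OCc1ccccc1
F13 | step 4 | racemic 4-(benzyloxy)-5-[4-(benzyloxy)-3-methoxyphenyl]furan-2(5H)-one | O=C1OC(c2ccc(OCc3ccccc3)c(OC)c2)C(OCc2ccccc2)=C1
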